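**Retrosynthetic overview**

1. Agrimol B is cut at its two ArCH2–Ar bonds into the central ring B ketone (phloroglucinol acylated with (S)-2-methylbutanoic acid, which supplies the only stereocentre) and two outer-ring Mannich bases that act as ortho-quinone methide precursors.
2. Outer ring (target locants: C1' butanoyl, C2' OH, C3' bridge CH2, C4' OH, C5' CH3, C6' OCH3): the strategy rests on the acyl carbon C1' and the hydroxyl carbon C2' being ring neighbours, with the C6' methoxyl on the other side of C1'. The C1'–C(=O) and C2'–O bonds are therefore made together by insertion of a C1'≡C2' aryne into the C–O bond of butanoic acid, the methoxyl steering oxygen to C2'.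
3. The aryne precursor, an ortho-silyl aryl triflate with C4'–O held as a benzyl ether, comes from 2,4-dihydroxy-3-methylbenzaldehyde by benzylation, methylation, Dakin-type oxidation, carbamate-directed ortho-silylation and triflation.
4. No ring is formed anywhere: the three benzene rings are bought. The outer ring is dressed first, ring B is acylated separately, and the two methylene bridges are made last.

Key step: step 7

**Route**

Step 1
Reactants: 1 2,4-dihydroxy-3-methylbenzaldehyde
Product: 2 4-(benzyloxy)-2-hydroxy-3-methylbenzaldehyde
Conditions: BnBr (1.05 equiv), NaHCO3, MeCN, 70 °C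
Reagents that add atoms: benzyl bromide, BrCc1ccccc1
Why: Regioselective Williamson etherification, since the 2-hydroxyl is hydrogen-bonded to the formyl group and a weak base should alkylate only the free 4-hydroxyl.

Step 2
Reactants: 2 4-(benzyloxy)-2-hydroxy-3-methylbenzaldehyde
Product: 3 4-(benzyloxy)-2-methoxy-3-methylbenzaldehyde
Conditions: MeI, K2CO3, DMF, rt
Reagents that add atoms: iodomethane, CI
Why: Williamson methylation, in which carbonate in a dipolar solvent opens the chelate and the only remaining phenol is methylated.

Step 3
Reactants: 3 4-(benzyloxy)-2-methoxy-3-methylbenzaldehyde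
Product: 5 4-(benzyloxy)-2-methoxy-3-methylphenol, via aryl formate 4 (not isolated)
Conditions: mCPBA, CH2Cl2, 0 °C to rt; then K2CO3 (cat.), MeOH, rt
Reagents that add atoms: meta-chloroperoxybenzoic acid, OOC(=O)c1cccc(Cl)c1
Why: Baeyer–Villiger (Dakin-type) oxidation, in which the electron-rich aryl group with ortho and para alkoxy substituents migrates in preference to hydride, followed by methanolysis of the formate that leaves the benzyl ether untouched.

Step 4
Reactants: 5 4-(benzyloxy)-2-methoxy-3-methylphenol
Product: 6 4-(benzyloxy)-2-methoxy-3-methylphenyl N-(propan-2-yl)carbamate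
Conditions: i-PrNCO, Et3N (cat.), CH2Cl2, rt
Reagents that add atoms: isopropyl isocyanate, CC(C)N=C=O
Why: Base-catalysed addition of the phenol to the isocyanate (carbamoylation) should give a secondary carbamate that directs metalation and can later be removed under mild basic conditions.

Step 5
Reactants: 6 4-(benzyloxy)-2-methoxy-3-methylphenyl N-(propan-2-yl)carbamate
Product: 10 4-(benzyloxy)-2-methoxy-3-methyl-6-(trimethylsilyl)phenyl N-(propan-2-yl)carbamate, via N-silyl carbamate 7 (not isolated), via aryllithium 8 (not isolated), via C-silyl N-silyl carbamate 9 (not isolated)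
Conditions: TBSOTf, TMEDA, Et2O, 0 °C to rt; n-BuLi (2.2 equiv), TMEDA, −78 °C; TMSCl, −78 °C to rt; aq. HCl work-up
Reagents that add atoms: chlorotrimethylsilane, C[Si](C)(C)Cl
Why: Directed ortho-metalation, in which in-situ N-silylation masks the N–H, the carbamate directs n-BuLi/TMEDA to its only free ortho position (C6 of the phenol), TMSCl traps the aryllithium and the acidic work-up removes the N-silyl group.

Step 6
Reactants: 10 4-(benzyloxy)-2-methoxy-3-methyl-6-(trimethylsilyl)phenyl N-(propan-2-yl)carbamate
Product: 12 4-(benzyloxy)-2-methoxy-3-methyl-6-(trimethylsilyl)phenyl trifluoromethanesulfonate, via silyl phenol 11 (not isolated)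
Conditions: DBU, Et2NH, MeCN, 40 °C; then PhNTf2, rt
Reagents that add atoms: N-phenylbis(trifluoromethanesulfonimide), O=S(=O)(N(c1ccccc1)S(=O)(=O)C(F)(F)F)C(F)(F)F
Why: Base-induced cleavage of the secondary carbamate (E1cB through the isocyanate, which diethylamine captures as a urea) followed by O-triflation of the phenoxide in the same flask, so that the ortho-silyl phenol, which is prone to protodesilylation, is never isolated.

Step 7
Reactants: 12 4-(benzyloxy)-2-methoxy-3-methyl-6-(trimethylsilyl)phenyl trifluoromethanesulfonate; 13 butanoic acid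
Product: 16 1-[4-(benzyloxy)-6-hydroxy-2-methoxy-3-methylphenyl]butan-1-one, via aryne 14 (not isolated), via aryl anion 15 (not isolated)
Conditions: 13 (1.2 equiv), CsF (4 equiv), THF, 125 °C, sealed tube
Reagents that add atoms: none
Why: CsF takes the silyl group, triflate leaves and aryne 14 (triple bond between C1' and C2') forms; caesium butanoate adds through oxygen to C2' to give aryl anion 15 at C1', which attacks the adjacent ester carbonyl through a four-membered transition state, so that the butanoyl group moves from oxygen to carbon and the C2'–O and C1'–C(=O) bonds are made in one operation. The closest known reaction type is the fluoride-induced insertion of arynes into the C–O bond of carboxylic acids to give ortho-hydroxyaryl ketones, in essence an anionic Fries-type 1,3 O-to-C acyl shift. No ring is closed and no stereocentre is formed. The selectivity needed is regiocontrol in the addition to the unsymmetrical aryne; the C6' methoxyl next to the triple bond distorts the aryne and stabilises charge at C1' inductively, so oxygen should add at the remote carbon C2' as with 3-methoxybenzyne, while C3' carries only hydrogen so that sterics agree and the distant C4' benzyloxy group has only a weak influence. The second need, an acyl shift faster than protonation of 15, is served by THF at 125 °C, only a slight excess of acid and excess CsF, which holds the acid as its caesium salt. The methyl and benzyl ethers are inert to fluoride and keep the two remaining oxygens differentiated for the later steps.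

Step 8
Reactants: 16 1-[4-(benzyloxy)-6-hydroxy-2-methoxy-3-methylphenyl]butan-1-one
Product: 17 1-(4,6-dihydroxy-2-methoxy-3-methylphenyl)butan-1-one
Conditions: H2 (1 atm), 10% Pd/C (palladium on carbon), EtOAc, rt
Reagents that add atoms: none
Why: Hydrogenolysis of the benzyl ether, in which the ketone, chelated by the ortho hydroxyl on an electron-rich ring, should not be reduced at ambient pressure and temperature.

Step 9
Reactants: 17 1-(4,6-dihydroxy-2-methoxy-3-methylphenyl)butan-1-one
Product: 18 1-{3-[(dimethylamino)methyl]-2,4-dihydroxy-6-methoxy-5-methylphenyl}butan-1-one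
Conditions: Me2N=CH2+ I− (N,N-dimethylmethyleneiminium iodide, 1.05 equiv), CH2Cl2, 0 °C to rt; then aq. NaHCO3
Reagents that add atoms: N,N-dimethylmethyleneiminium iodide, C=[N+](C)C.[I-]
Why: Mannich reaction with a preformed iminium salt, in which the only unsubstituted ring carbon (C3', between two hydroxyls) is strongly nucleophilic and is aminomethylated without a free formaldehyde source that could cause homocoupling.

Step 10
Reactants: 19 (S)-2-methylbutanoic acid; 20 phloroglucinol
Product: 22 (2S)-2-methyl-1-(2,4,6-trihydroxyphenyl)butan-1-one, via acid chloride 21 (not isolated)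
Conditions: (COCl)2, DMF (cat.), CH2Cl2, 0 °C to rt; then 20, AlCl3 (3.5 equiv), PhNO2/CH2Cl2, 0 °C to rt; aq. HCl work-up
Reagents that add atoms: none
Why: Friedel–Crafts acylation of the symmetrical triphenol, which can give only one C-acyl product and is deactivated against a second acylation, with the stereocentre carried over from the acid and the temperature held at or below rt to suppress ketene formation and enolisation.

Step 11
Reactants: 18 1-{3-[(dimethylamino)methyl]-2,4-dihydroxy-6-methoxy-5-methylphenyl}butan-1-one (2.2 equiv); 22 (2S)-2-methyl-1-(2,4,6-trihydroxyphenyl)butan-1-one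
Product: 25 agrimol B, via ortho-quinone methide 23 (not isolated), via mono-bridged dimer 24 (not isolated)
Conditions: 1,4-dioxane, 95 °C, slow N2 stream
Reagents that add atoms: none
Why: Thermal loss of dimethylamine from the phenolic Mannich base gives an ortho-quinone methide that takes up ring B at its two free carbons C3 and C5 in turn (Michael addition, a Friedel–Crafts-type alkylation), homocoupling being excluded because the electrophile has no free ring position and the nucleophile no CH2 donor, while the stereocentre should survive because the phenoxide-conjugated ring B ketone is reluctant to enolise.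

**Compound list**

1 | 2,4-dihydroxy-3-methylbenzaldehyde | Cc1c(O)ccc(C=O)c1O | starting material
2 | 4-(benzyloxy)-2-hydroxy-3-methylbenzaldehyde | Cc1c(OCc2ccccc2)ccc(C=O)c1O | intermediate
3 | 4-(benzyloxy)-2-methoxy-3-methylbenzaldehyde | COc1c(C)c(OCc2ccccc2)ccc1C=O | intermediate
4 | 4-(benzyloxy)-2-methoxy-3-methylphenyl formate (not isolated) | COc1c(C)c(OCc2ccccc2)ccc1OC=O | intermediate
5 | 4-(benzyloxy)-2-methoxy-3-methylphenol | COc1c(C)c(OCc2ccccc2)ccc1O | intermediate
6 | 4-(benzyloxy)-2-methoxy-3-methylphenyl N-(propan-2-yl)carbamate | COc1c(C)c(OCc2ccccc2)ccc1OC(=O)NC(C)C | intermediate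
7 | 4-(benzyloxy)-2-methoxy-3-methylphenyl N-(tert-butyldimethylsilyl)-N-(propan-2-yl)carbamate (not isolated) | COc1c(C)c(OCc2ccccc2)ccc1OC(=O)N(C(C)C)[Si](C)(C)C(C)(C)C | intermediate
8 | [5-(benzyloxy)-2-{[(tert-butyldimethylsilyl)(propan-2-yl)carbamoyl]oxy}-3-methoxy-4-methylphenyl]lithium (not isolated) | COc1c(C)c(OCc2ccccc2)cc([Li])c1OC(=O)N(C(C)C)[Si](C)(C)C(C)(C)C | intermediate
9 | 4-(benzyloxy)-2-methoxy-3-methyl-6-(trimethylsilyl)phenyl N-(tert-butyldimethylsilyl)-N-(propan-2-yl)carbamate (not isolated) | COc1c(C)c(OCc2ccccc2)cc([Si](C)(C)C)c1OC(=O)N(C(C)C)[Si](C)(C)C(C)(C)C | intermediate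
10 | 4-(benzyloxy)-2-methoxy-3-methyl-6-(trimethylsilyl)phenyl N-(propan-2-yl)carbamate | COc1c(C)c(OCc2ccccc2)cc([Si](C)(C)C)c1OC(=O)NC(C)C | intermediate
11 | 4-(benzyloxy)-2-methoxy-3-methyl-6-(trimethylsilyl)phenol (not isolated) | COc1c(C)c(OCc2ccccc2)cc([Si](C)(C)C)c1O | intermediate
12 | 4-(benzyloxy)-2-methoxy-3-methyl-6-(trimethylsilyl)phenyl trifluoromethanesulfonate | COc1c(C)c(OCc2ccccc2)cc([Si](C)(C)C)c1OS(=O)(=O)C(F)(F)F | intermediate
13 | butanoic acid | CCCC(=O)O | starting material
14 | 5-(benzyloxy)-3-methoxy-4-methyl-1,2-didehydrobenzene, the aryne (not isolated) | COC1=C(C)C(OCc2ccccc2)=CC#C1 | intermediate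
15 | caesium 4-(benzyloxy)-2-(butanoyloxy)-6-methoxy-5-methylbenzen-1-ide (not isolated) | CCCC(=O)Oc1cc(OCc2ccccc2)c(C)c(OC)[c-]1.[Cs+] | intermediate
16 | 1-[4-(benzyloxy)-6-hydroxy-2-methoxy-3-methylphenyl]butan-1-one | CCCC(=O)c1c(O)cc(OCc2ccccc2)c(C)c1OC | intermediate
17 | 1-(4,6-dihydroxy-2-methoxy-3-methylphenyl)butan-1-one | CCCC(=O)c1c(O)cc(O)c(C)c1OC | intermediate
18 | 1-{3-[(dimethylamino)methyl]-2,4-dihydroxy-6-methoxy-5-methylphenyl}butan-1-one | CCCC(=O)c1c(O)c(CN(C)C)c(O)c(C)c1OC | intermediate
19 | (S)-2-methylbutanoic acid | CC[C@H](C)C(=O)O | starting material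
20 | phloroglucinol (benzene-1,3,5-triol) | Oc1cc(O)cc(O)c1 | starting material
21 | (S)-2-methylbutanoyl chloride (not isolated) | CC[C@H](C)C(=O)Cl | intermediate
22 | (2S)-2-methyl-1-(2,4,6-trihydroxyphenyl)butan-1-one, the ring B ketone | CC[C@H](C)C(=O)c1c(O)cc(O)cc1O | intermediate
23 | 4-butanoyl-5-hydroxy-3-methoxy-2-methyl-6-methylidenecyclohexa-2,4-dien-1-one, the ortho-quinone methide (not isolated) | CCCC(=O)C1=C(O)C(=C)C(=O)C(C)=C1OC | intermediate
24 | (2S)-1-{3-[(3-butanoyl-2,6-dihydroxy-4-methoxy-5-methylphenyl)methyl]-2,4,6-trihydroxyphenyl}-2-methylbutan-1-one (not isolated) | CCCC(=O)c1c(O)c(Cc2c(O)cc(O)c(C(=O)[C@@H](C)CC)c2O)c(O)c(C)c1OC | intermediate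
25 | agrimol B, (2S)-1-{3,5-bis[(3-butanoyl-2,6-dihydroxy-4-methoxy-5-methylphenyl)methyl]-2,4,6-trihydroxyphenyl}-2-methylbutan-1-one | CCCC(=O)c1c(O)c(Cc2c(O)c(Cc3c(O)c(C)c(OC)c(C(=O)CCC)c3O)c(O)c(C(=O)[C@@H](C)CC)c2O)c(O)c(C)c1OC | target

**Step count**

Total: 11 steps. Longest linear sequence: 10 steps (steps 1 to 9, then step 11); step 10 is the ring B branch.

**Steps most likely to fail, with fallbacks**

Step 7 (aryne insertion). The aryl anion 15 may be protonated by butanoic acid or HF before the acyl group has moved, which would stop the sequence at O-arylation, or the carboxylate may add with poor regiocontrol. The fallback sets out from 12 and comes back at 16. The same aryne is generated with CsF in DMF at rt in the absence of any acid. DMF inserts with its C=O bond (oxygen to C2', carbon to C1', [2+2] addition then ring opening) to give 3-(benzyloxy)-6-[(dimethylamino)methylidene]-5-methoxy-4-methylcyclohexa-2,4-dien-1-one F1, which is hydrolysed on aqueous work-up to 4-(benzyloxy)-6-hydroxy-2-methoxy-3-methylbenzaldehyde F2. Addition of n-PrMgBr (2.2 equiv, THF, 0 °C) should give racemic 1-[4-(benzyloxy)-6-hydroxy-2-methoxy-3-methylphenyl]butan-1-ol F3, and oxidation of the benzylic alcohol with MnO2 (CH2Cl2, rt) should give 16. The C1'–C bond is then made by π-insertion of a one-carbon unit with no proton donor present, and the chain is completed by Grignard addition and oxidation.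

Step 11 (double methylene bridging). CH2 units may be exchanged between rings through reversible ortho-quinone methide formation, which would scramble the partners towards the symmetrical bis(outer-ring)methane. The reaction may also stop at the mono-bridged stage 24, or loss of dimethylamine from the chelated Mannich base may be slow. The fallback sets out from 22 (with 17 as partner) and comes back at 25, with the roles of the rings reversed. Ring B ketone 22 is aminomethylated twice with N,N-dimethylmethyleneiminium iodide (2.1 equiv, CH2Cl2, rt, then aq. NaHCO3) to give (2S)-1-{3,5-bis[(dimethylamino)methyl]-2,4,6-trihydroxyphenyl}-2-methylbutan-1-one F4. F4 is then heated with an excess of outer ketone 17 (3 equiv, 1,4-dioxane, 95 °C). Ring B then carries both electrophilic carbons and the outer ketone serves as a recoverable nucleophile with a single free position.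

Step 5 (ortho-silylation). n-BuLi may deprotonate the benzylic CH2 of the benzyl ether (followed by Wittig rearrangement) or C5 next to the benzyloxy group instead of C6 next to the carbamate. The fallback sets out from 5 and comes back at 12, bypassing steps 4 to 6. Ortho-selective bromination of phenol 5 (NBS, i-Pr2NH cat., CH2Cl2, 0 °C) should give 4-(benzyloxy)-6-bromo-2-methoxy-3-methylphenol F5. O-Silylation (HMDS, THF, 65 °C) gives [4-(benzyloxy)-6-bromo-2-methoxy-3-methylphenoxy]trimethylsilane F6. Bromine–lithium exchange (n-BuLi, THF, −100 °C) then triggers a 1,3 O-to-C silyl shift (retro-Brook), and the resulting lithium phenoxide is trapped with Tf2O to give 12. The site of metalation is then fixed by the halogen and not by competitive deprotonation.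

**Further compounds**

F1 | step 7 | 3-(benzyloxy)-6-[(dimethylamino)methylidene]-5-methoxy-4-methylcyclohexa-2,4-dien-1-one | CN(C)C=C1C(=O)C=C(OCc2ccccc2)C(C)=C1OC
F2 | step 7 | 4-(benzyloxy)-6-hydroxy-2-methoxy-3-methylbenzaldehyde | O=Cc1c(O)cc(OCc2ccccc2)c(C)c1OC
F3 | step 7 | 1-[4-(benzyloxy)-6-hydroxy-2-methoxy-3-methylphenyl]butan-1-ol (racemic) | CCCC(O)c1c(O)cc(OCc2ccccc2)c(C)c1OC
F4 | step 11 | (2S)-1-{3,5-bis[(dimethylamino)methyl]-2,4,6-trihydroxyphenyl}-2-methylbutan-1-one | CC[C@H](C)C(=O)c1c(O)c(CN(C)C)c(O)c(CN(C)C)c1O
F5 | step 5 | 4-(benzyloxy)-6-bromo-2-methoxy-3-methylphenol | COc1c(C)c(OCc2ccccc2)cc(Br)c1O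
F6 | step 5 | [4-(benzyloxy)-6-bromo-2-methoxy-3-methylphenoxy]trimethylsilane | COc1c(C)c(OCc2ccccc2)cc(Br)c1O[Si](C)(C)C
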